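## Analysis of the target

Nymphaeol A is a flavanone: ring A, a phloroglucinol-type benzene, is fused to the dihydropyranone ring C, which carries the catechol ring B at C2; ring A bears hydroxyls at C5 and C7 and a geranyl chain at C6. There is one stereocentre, C2 (S), so no relative configuration has to be controlled, but the centre is fragile: the C2–O1 bond is β to the C4 carbonyl and opens by β-elimination under base, and the para-oxygenated ring B helps it to ionise under strong acid. The two trisubstituted alkenes of the side chain lie next to the C5 and C7 hydroxyls and close to chromans under strong acid, and the catechol is easily oxidised. The main difficulty is regiochemical: in a 5,7-dihydroxyflavanone C6 and C8 are almost equally nucleophilic, so direct C-geranylation would give mixtures with the 8-isomer and with O- and bis-alkylated material. The route rests on the substitution pattern of ring A itself: C6 lies between the oxygenated carbons C5 and C7 and para to C8a, which carries O1, while C8 and, before ring C is closed, C4a are CH. That sequence (hydroxyl carbon, alkyl carbon, siloxy carbon, CH, alkoxy carbon, CH) is what a 1-siloxyalkyne and a 3-alkoxycyclobutenone give on heating, with the three oxygens told apart from the start. Apart from its protecting groups such a ring is symmetric about the C6···C8a axis, so acylation of either CH next to O1 leads to the same flavanone; and if the alkoxy group of the cyclobutenone already is the (S)-configured C2 fragment, O1–C2 never has to be made at a stage where it could scramble.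

## Retrosynthetic reasoning

**Protecting groups (25 ⇐ 24 ⇐ 23).** Only O–C(acetal) and O–Si bonds are cut. The silyl group on O7 in 23 is the one that arrives with the alkyne, and the acetals on ring B are stable to hydride, amide base, heat and hydroxide. The forward steps must free four phenols without base strong enough to open ring C and without acid strong enough to protonate the side-chain alkenes.

**Ring C (23 ⇐ 20 ⇐ 19).** The C4–C4a bond is cut. Ring A of the acid 20 is a tri-oxygenated arene whose two CH positions flank O1 and are the most nucleophilic carbons in the molecule. Acylation at either one gives, after desilylation, the same 24, so no regiochemical control is needed. Cutting O1–C2 instead would mean closing ring C by conjugate addition at the end, which would create C2 under reversible conditions. The forward reaction has to activate the acid without a strong protic or Lewis acid. The acid 20 comes from the ester 19, because a free carboxylic acid would add to the ketenes of the key step and protonate the siloxyalkyne.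

**Ring A (19 ⇐ 14 + 6).** This is the key disconnection. Ring A is taken apart into the cyclobutenone 14 and the siloxyalkyne 6. Two skeletal bonds are cut in 19: hydroxyl carbon to geranyl carbon, and siloxy carbon to its CH neighbour. With the ring closure expected in 23 these are C5–C6 and C7–C8. The cut removes electrophilic geranylation altogether: the geranyl carbon is an alkyne carbon and can only end between the two oxygenated carbons. The hydroxyl (from the ketene carbonyl), the siloxy group (from 6) and O1 (from the alkoxy group of 14) are distinguished by origin. The forward reaction has to open 14 thermally, add 6 with the right orientation and aromatise, under neutral conditions that leave C2, the ester and the alkenes alone.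

**Siloxyalkyne (6 ⇐ 3 ⇐ 1 + 2).** The O–C(sp) bond is cut first, giving the terminal alkyne 3, whose acetylide is oxygenated and silylated in one flask. The C–C bond between the allylic carbon and the alkyne is then cut to geranyl bromide 1 and the acetylene Grignard reagent 2. The E alkene is bought with 1 and is never touched.

**Cyclobutenone (14 ⇐ 10 + 13; 13 ⇐ 11 + 12).** The vinylogous ester C–O bond is cut on the ring side, not at the benzylic carbon. The alcohol 10 then acts as nucleophile and its C–O bond is never broken, so its configuration is retained. The opposite cut would need a substitution at a para-oxygenated benzylic carbon, which ionises easily. The exchange is run with weak acid and not with alkoxide, because alkoxides open cyclobutenones by attack at the carbonyl and because 14 carries a good leaving group β to an ester. The ethoxy compound 13 comes from ethoxyacetylene 11 and ketene 12, generated in the flask.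

**Chiral alcohol (10 ⇐ 9 ⇐ 8 ⇐ 7).** The C–H bond at the carbinol carbon is cut: the only stereocentre of the synthesis is set by asymmetric reduction of the aryl ketone 9, a reaction with a predictable sense. The β-keto ester 9 is cut between the ketone α-carbon and the ester carbon to the methyl ketone 8, which is the doubly protected form of the commercial acetophenone 7.

## Alternatives that were turned down

**Alternative 1:** The C2–C3 bond is cut. Ring C would be closed last from the diazoketone A1, in which O1 is a benzyl ether and all four phenols are silyl ethers. A rhodium carbene at C3 would insert into one of the two enantiotopic benzylic C–H bonds under a chiral dirhodium tetracarboxylate such as Rh2(PTTL)4 (whichever enantiomer leads to S at C2), giving the tetrasilyl ether A2.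
- For: the C–C bond, ring C and C2 are made together at a late stage by catalyst control, so nothing chiral has to be carried. The C–H bond is activated by both oxygen and aryl. One fluoride step ends the synthesis, which is a shorter and gentler end-game than the chosen one.
- Against: diazoketones without a donor group give weaker enantiocontrol in C–H insertion. The carbene has easier paths: attack on O1 gives an oxonium ylide that rearranges with benzyl shift to a benzofuranone, and the alkenes and ring B can be cyclopropanated. A1 also needs a 6-geranyl acetophenone with three differentiated oxygens, so the C6/C8 question is only moved to the start.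
- Comparison: the chosen strategy fixes the geranyl position by construction and takes C2 from a ketone reduction. It pays with a stereocentre carried through eight steps and four steps after the key step.

**Alternative 2:** The O1–C2 and C3–C4 bonds are cut. The salicylaldehyde A3 would be converted with an orthoformate and acid into a 4-methoxy ortho-quinone methide, which adds the styrene A4 in a hetero-Diels–Alder reaction to give the 2,4-cis 4-methoxyflavan A5.
- For: it is the most convergent plan, with two bonds and ring C from two simple halves. The orientation of the cycloaddition is fixed by polarity. The aldehyde precursor of A3 has two equivalent free ring carbons, so mono-geranylation has one outcome; on this point it is as strong as the benzannulation.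
- Against: C2 is made in an acid-catalysed reaction of a cationic intermediate, so the absolute configuration would depend on a chiral acid that is not established for such partners. C4 arrives at the wrong oxidation level, and its ether must be hydrolysed and oxidised through a very ionisable benzylic position, under acid, with the alkenes and acetals present. In A3 the two chelated hydroxyls flanking the aldehyde must be told apart, and which one becomes O1 decides 6- against 8-geranyl.
- Comparison: the chosen route has more steps in its longest line, but C4 is formed as a carbonyl, O1 is distinguished by its origin and C2 comes from a reliable reduction.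

**Alternative 3:** The C4a–C5 bond of ring A is cut. Ring C exists first as an (S)-dihydropyranone in the keto ester A6. Base would form the extended enolate, C4a would attack the methyl ester, and loss of methanol and enolisation would give A7, which is identical with 24.
- For: the geranyl position is fixed by construction, as in the chosen route. The stereocentre could come from a catalytic hetero-Diels–Alder reaction. The product is already 24, so one step remains against four; this end-game is clearly stronger.
- Against: the key step needs strong base on a ring whose C3–H is acidic and whose O1 is a vinylogous carboxylate leaving group, so β-elimination opens ring C and erases C2. The most acidic proton of A6 is the one on the geranyl-bearing carbon, so a polyanion is needed, and C4a is only a modest nucleophile. Building A6 needs further enolate steps with the same hazard.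
- Comparison: the chosen key step uses neither acid nor base, which is what the C2 centre needs, at the cost of the longer end-game.

Key step: step 8

## Remarks before the steps

- Geranyl means (2E)-3,7-dimethylocta-2,6-dien-1-yl; flavanone numbering (O1, C2…C8a, ring B primed) is used throughout.
- Assumption: 3',4'-dihydroxyacetophenone is taken as the commercial source of ring B, because carboxylation of its methyl ketone reaches the β-keto ester in fewer steps than homologation of a benzoic acid.
- Assumption: the facial sense of the transfer hydrogenation in step 5 is assigned by the usual aryl-ketone model; should the β-keto ester behave otherwise, the enantiomeric ligand would be used.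

## Route

Step 1
Reactants: 1 geranyl bromide; 2 ethynylmagnesium bromide
Product: 3 (E)-5,9-dimethyldeca-4,8-dien-1-yne
Conditions: 2 (3 equiv), CuCl (10 mol%), THF, 0 → 50 °C
Reagents that add atoms: none
Why: Copper-catalysed coupling of an alkynyl Grignard reagent with a primary allylic bromide; attack at the primary carbon is favoured because the other terminus would give a quaternary centre, the 2E alkene is not involved, and the excess of 2 suppresses a second allylation of the product acetylide.

Step 2
Reactants: 3 (E)-5,9-dimethyldeca-4,8-dien-1-yne
Product: 6 (E)-triisopropyl[(5,9-dimethyldeca-4,8-dien-1-yn-1-yl)oxy]silane, via lithium acetylide 4 (not isolated), via lithium ynolate 5 (not isolated)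
Conditions: LiN(SiMe3)2, THF, −78 °C; t-BuOOLi (from t-BuOOH and LiN(SiMe3)2), −78 → 0 °C; i-Pr3SiOTf, −78 → 0 °C
Reagents that add atoms: tert-butyl hydroperoxide CC(C)(C)OO; triisopropylsilyl trifluoromethanesulfonate CC(C)[Si](OS(=O)(=O)C(F)(F)F)(C(C)C)C(C)C
Why: Oxidation of a lithium acetylide by lithium tert-butyl peroxide to the ynolate, then O-silylation with a hindered silyl triflate, is the standard entry to 1-siloxyalkynes; the alkynyl C–H is much more acidic than the allylic-propargylic CH2, so the amide base at −78 °C should form 4 without isomerising the skipped enyne, and the bulky silyl group ends on oxygen.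

Step 3
Reactants: 7 3',4'-dihydroxyacetophenone
Product: 8 1-[3,4-bis(methoxymethoxy)phenyl]ethan-1-one
Conditions: MeOCH2Cl, i-Pr2NEt, CH2Cl2, 0 °C → rt
Reagents that add atoms: chloromethyl methyl ether COCCl
Why: O-Alkylation of both phenols to methoxymethyl acetals; these survive hydride, amide base, heat and hydroxide and are removed together at the end.

Step 4
Reactants: 8 1-[3,4-bis(methoxymethoxy)phenyl]ethan-1-one
Product: 9 methyl 3-[3,4-bis(methoxymethoxy)phenyl]-3-oxopropanoate
Conditions: NaH, (MeO)2CO, THF, reflux; aq. NH4Cl
Reagents that add atoms: dimethyl carbonate COC(=O)OC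
Why: Claisen-type C-acylation of the methyl ketone enolate with a carbonate; the product is held as its sodium enolate, which drives the reaction and prevents a second acylation.

Step 5
Reactants: 9 methyl 3-[3,4-bis(methoxymethoxy)phenyl]-3-oxopropanoate
Product: 10 methyl (S)-3-[3,4-bis(methoxymethoxy)phenyl]-3-hydroxypropanoate
Conditions: RuCl[(S,S)-TsDPEN](p-cymene) (1 mol%), HCO2H/Et3N (5:2), EtOAc, 40 °C
Reagents that add atoms: none
Why: Noyori–Ikariya asymmetric transfer hydrogenation of an aryl ketone; with the (S,S)-ligand the hydride is delivered to the face that gives (S)-carbinols of aryl alkyl ketones, and the CH2CO2Me group takes the place of the methyl group without changing the CIP order, so the future C2 is set here as S.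

Step 6
Reactants: 11 ethoxyacetylene
Product: 13 3-ethoxycyclobut-2-en-1-one, via ketene 12 (not isolated)
Conditions: AcCl, Et3N, Et2O, 0 °C → rt
Reagents that add atoms: acetyl chloride CC(=O)Cl
Why: [2+2] Cycloaddition of ketene, formed by dehydrochlorination of acetyl chloride, with an ynol ether; the nucleophilic terminal carbon of 11 bonds to the ketene carbonyl carbon, which places the ethoxy group at C3 of the ring.

Step 7
Reactants: 10 methyl (S)-3-[3,4-bis(methoxymethoxy)phenyl]-3-hydroxypropanoate; 13 3-ethoxycyclobut-2-en-1-one
Product: 14 methyl (S)-3-[3,4-bis(methoxymethoxy)phenyl]-3-[(3-oxocyclobut-1-en-1-yl)oxy]propanoate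
Conditions: 13 (3 equiv), pyridinium p-toluenesulfonate (15 mol%), 5 Å MS, ClCH2CH2Cl, 40 °C
Reagents that add atoms: none
Why: Acid-catalysed transetherification of a vinylogous ester (the alcohol adds to C3 of the O-protonated enone, then ethanol is lost); the benzylic C–O bond of 10 is not broken, so the S configuration is retained, and a weak acid is chosen because the carbonyl oxygen of the vinylogous ester is far more basic than the benzylic oxygen, so exchange should outrun ionisation at the benzylic carbon and acetal cleavage while the sieves and the excess of 13 pull the equilibrium.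

Step 8
Reactants: 14 methyl (S)-3-[3,4-bis(methoxymethoxy)phenyl]-3-[(3-oxocyclobut-1-en-1-yl)oxy]propanoate; 6 (E)-triisopropyl[(5,9-dimethyldeca-4,8-dien-1-yn-1-yl)oxy]silane
Product: 19 methyl (S)-3-[3,4-bis(methoxymethoxy)phenyl]-3-[4-geranyl-3-hydroxy-5-(triisopropylsilyloxy)phenoxy]propanoate, via vinylketene 15 (not isolated), via vinylcyclobutenone 16 (not isolated), via dienylketene 17 (not isolated), via cyclohexadienone 18 (not isolated)
Conditions: 6 (1.5 equiv), PhMe (0.5 M), 80 → 110 °C, sealed tube, Ar
Reagents that add atoms: none
Why: Danheiser benzannulation, a known cascade of four pericyclic steps, applied here to a 3-alkoxycyclobutenone with a chiral alkoxy group. Heating opens 14 by 4π-electrocyclic cleavage of the bond between the carbonyl carbon and the ring CH2 to give the vinylketene 15, whose ketene C=C adds the electron-rich alkyne 6 in a [2+2] cycloaddition to the vinylcyclobutenone 16. A second, reversible 4π-electrocyclic opening gives the dienylketene 17, and the isomer with the vinyl group turned towards the ketene closes ring A by thermal disrotatory 6π-electrocyclisation (ketene carbon to vinyl CH2) to the cyclohexadienone 18, which tautomerises irreversibly to the phenol 19. The selectivity that matters is the orientation of the [2+2] step: the siloxy oxygen makes the geranyl-bearing alkyne carbon the nucleophilic one, it bonds to the electrophilic ketene carbonyl carbon, and so geranyl ends between the new hydroxyl carbon and the siloxy carbon with the alkoxy carbon para to it. No stereocentre is formed; the existing one is a spectator sp3 carbon on the ether oxygen, and nothing in the neutral aprotic medium can ionise or deprotonate next to it. Chemoselectivity rests on the ketene reacting much faster with the siloxyalkyne than with the isolated trisubstituted alkenes or the ester, and the excess of 6 keeps 15 from being intercepted by the phenol 19. The donor oxygen at C3 stabilises 14 as a vinylogous ester, so a higher temperature than for 3-alkylcyclobutenones is planned.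

Step 9
Reactants: 19 methyl (S)-3-[3,4-bis(methoxymethoxy)phenyl]-3-[4-geranyl-3-hydroxy-5-(triisopropylsilyloxy)phenoxy]propanoate
Product: 20 (S)-3-[3,4-bis(methoxymethoxy)phenyl]-3-[4-geranyl-3-hydroxy-5-(triisopropylsilyloxy)phenoxy]propanoic acid
Conditions: LiOH, THF/H2O, 0 °C → rt; then dil. HCl to pH 4, 0 °C
Reagents that add atoms: lithium hydroxide [Li+].[OH-]
Why: Ester saponification; hydroxide attack at the ester carbonyl is faster than α-deprotonation, and once the carboxylate has formed, β-elimination of the aryloxide is shut off; the hindered aryl silyl ether should survive, and its loss would do no harm because that oxygen is free in the target.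

Step 10
Reactants: 20 (S)-3-[3,4-bis(methoxymethoxy)phenyl]-3-[4-geranyl-3-hydroxy-5-(triisopropylsilyloxy)phenoxy]propanoic acid
Product: 23 (S)-6-geranyl-5-hydroxy-3',4'-bis(methoxymethoxy)-7-(triisopropylsilyloxy)flavanone, via mixed anhydride 21 (not isolated), via flavanone trifluoroacetate 22 (not isolated)
Conditions: (CF3CO)2O (3 equiv), CH2Cl2 (0.02 M), 0 °C → rt; then MeOH, 0 °C
Reagents that add atoms: none
Why: Intramolecular Friedel–Crafts acylation through the mixed trifluoroacetic anhydride; ring A is a phloroglucinol-type arene, so no Lewis acid is needed, and the six-membered ring C should close at the less hindered CH para to the siloxy group, while the phenol is trifluoroacetylated in passing and freed by methanolysis. Closure at the other CH would only exchange the positions of silyl group and hydroxyl, and step 11 leads from there to the same 24.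

Step 11
Reactants: 23 (S)-6-geranyl-5-hydroxy-3',4'-bis(methoxymethoxy)-7-(triisopropylsilyloxy)flavanone
Product: 24 (S)-6-geranyl-5,7-dihydroxy-3',4'-bis(methoxymethoxy)flavanone
Conditions: Bu4NF, AcOH (1:1), THF, 0 °C
Reagents that add atoms: none
Why: Fluoride cleavage of an aryl silyl ether; the acetic acid buffer keeps the medium from becoming basic, so ring C is not opened and C2 is not racemised.

Step 12
Reactants: 24 (S)-6-geranyl-5,7-dihydroxy-3',4'-bis(methoxymethoxy)flavanone
Product: 25 nymphaeol A
Conditions: 3 M HCl (aq), MeOH, rt → 40 °C
Reagents that add atoms: none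
Why: Acid-catalysed methanolysis of the two methoxymethyl acetals; flavanones keep their configuration in dilute acid, and at this acid strength and temperature protonation of the trisubstituted alkenes should be slower than acetal exchange.

## Compound list

1 | geranyl bromide | CC(C)=CCC/C(C)=C/CBr | starting material
2 | ethynylmagnesium bromide | C#C[Mg]Br | starting material
3 | (E)-5,9-dimethyldeca-4,8-dien-1-yne | CC(C)=CCC/C(C)=C/CC#C | intermediate
4 | lithium (E)-5,9-dimethyldeca-4,8-dien-1-yn-1-ide | CC(C)=CCC/C(C)=C/CC#C[Li] | intermediate (not isolated)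
5 | lithium (E)-5,9-dimethyldeca-4,8-dien-1-yn-1-olate | CC(C)=CCC/C(C)=C/CC#C[O-].[Li+] | intermediate (not isolated)
6 | (E)-triisopropyl[(5,9-dimethyldeca-4,8-dien-1-yn-1-yl)oxy]silane | CC(C)=CCC/C(C)=C/CC#CO[Si](C(C)C)(C(C)C)C(C)C | intermediate
7 | 3',4'-dihydroxyacetophenone | CC(=O)c1ccc(O)c(O)c1 | starting material
8 | 1-[3,4-bis(methoxymethoxy)phenyl]ethan-1-one | CC(=O)c1ccc(OCOC)c(OCOC)c1 | intermediate
9 | methyl 3-[3,4-bis(methoxymethoxy)phenyl]-3-oxopropanoate | COC(=O)CC(=O)c1ccc(OCOC)c(OCOC)c1 | intermediate
10 | methyl (S)-3-[3,4-bis(methoxymethoxy)phenyl]-3-hydroxypropanoate | COC(=O)C[C@@H](c1ccc(OCOC)c(OCOC)c1)O | intermediate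
11 | ethoxyacetylene | CCOC#C | starting material
12 | ketene | C=C=O | intermediate (not isolated)
13 | 3-ethoxycyclobut-2-en-1-one | CCOC1=CC(=O)C1 | intermediate
14 | methyl (S)-3-[3,4-bis(methoxymethoxy)phenyl]-3-[(3-oxocyclobut-1-en-1-yl)oxy]propanoate | COC(=O)C[C@@H](c1ccc(OCOC)c(OCOC)c1)OC1=CC(=O)C1 | intermediate
15 | methyl (S)-3-[3,4-bis(methoxymethoxy)phenyl]-3-[(4-oxobuta-1,3-dien-2-yl)oxy]propanoate | COC(=O)C[C@@H](c1ccc(OCOC)c(OCOC)c1)OC(=C)C=C=O | intermediate (not isolated)
16 | methyl (3S)-3-[3,4-bis(methoxymethoxy)phenyl]-3-({1-[3-geranyl-4-oxo-2-(triisopropylsilyloxy)cyclobut-2-en-1-yl]ethenyl}oxy)propanoate, both epimers at the ring carbon | COC(=O)C[C@@H](c1ccc(OCOC)c(OCOC)c1)OC(=C)C1C(=O)C(C/C=C(\C)CCC=C(C)C)=C1O[Si](C(C)C)(C(C)C)C(C)C | intermediate (not isolated)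
17 | methyl (S)-3-[3,4-bis(methoxymethoxy)phenyl]-3-{[(3E)-5-geranyl-6-oxo-4-(triisopropylsilyloxy)hexa-1,3,5-trien-2-yl]oxy}propanoate | COC(=O)C[C@@H](c1ccc(OCOC)c(OCOC)c1)OC(=C)/C=C(/O[Si](C(C)C)(C(C)C)C(C)C)C(C/C=C(\C)CCC=C(C)C)=C=O | intermediate (not isolated)
18 | methyl (S)-3-[3,4-bis(methoxymethoxy)phenyl]-3-{[4-geranyl-5-oxo-3-(triisopropylsilyloxy)cyclohexa-1,3-dien-1-yl]oxy}propanoate | COC(=O)C[C@@H](c1ccc(OCOC)c(OCOC)c1)OC1=CC(O[Si](C(C)C)(C(C)C)C(C)C)=C(C/C=C(\C)CCC=C(C)C)C(=O)C1 | intermediate (not isolated)
19 | methyl (S)-3-[3,4-bis(methoxymethoxy)phenyl]-3-[4-geranyl-3-hydroxy-5-(triisopropylsilyloxy)phenoxy]propanoate | CC(C)=CCC/C(C)=C/Cc1c(O)cc(O[C@@H](CC(=O)OC)c2ccc(OCOC)c(OCOC)c2)cc1O[Si](C(C)C)(C(C)C)C(C)C | intermediate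
20 | (S)-3-[3,4-bis(methoxymethoxy)phenyl]-3-[4-geranyl-3-hydroxy-5-(triisopropylsilyloxy)phenoxy]propanoic acid | CC(C)=CCC/C(C)=C/Cc1c(O)cc(O[C@@H](CC(=O)O)c2ccc(OCOC)c(OCOC)c2)cc1O[Si](C(C)C)(C(C)C)C(C)C | intermediate
21 | (S)-3-[3,4-bis(methoxymethoxy)phenyl]-3-[4-geranyl-3-(trifluoroacetoxy)-5-(triisopropylsilyloxy)phenoxy]propanoic trifluoroacetic anhydride | CC(C)=CCC/C(C)=C/Cc1c(OC(=O)C(F)(F)F)cc(O[C@@H](CC(=O)OC(=O)C(F)(F)F)c2ccc(OCOC)c(OCOC)c2)cc1O[Si](C(C)C)(C(C)C)C(C)C | intermediate (not isolated)
22 | (S)-6-geranyl-3',4'-bis(methoxymethoxy)-5-(trifluoroacetoxy)-7-(triisopropylsilyloxy)flavanone | CC(C)=CCC/C(C)=C/Cc1c(O[Si](C(C)C)(C(C)C)C(C)C)cc2c(c1OC(=O)C(F)(F)F)C(=O)C[C@@H](c1ccc(OCOC)c(OCOC)c1)O2 | intermediate (not isolated)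
23 | (S)-6-geranyl-5-hydroxy-3',4'-bis(methoxymethoxy)-7-(triisopropylsilyloxy)flavanone | CC(C)=CCC/C(C)=C/Cc1c(O[Si](C(C)C)(C(C)C)C(C)C)cc2c(c1O)C(=O)C[C@@H](c1ccc(OCOC)c(OCOC)c1)O2 | intermediate
24 | (S)-6-geranyl-5,7-dihydroxy-3',4'-bis(methoxymethoxy)flavanone | CC(C)=CCC/C(C)=C/Cc1c(O)cc2c(c1O)C(=O)C[C@@H](c1ccc(OCOC)c(OCOC)c1)O2 | intermediate
25 | nymphaeol A, (S)-6-geranyl-5,7,3',4'-tetrahydroxyflavanone | CC(C)=CCC/C(C)=C/Cc1c(O)cc2c(c1O)C(=O)C[C@@H](c1ccc(O)c(O)c1)O2 | target

## Step count and least certain steps

Total step count: 12. Longest linear sequence: 9 steps (7 → 8 → 9 → 10 → 14 → 19 → 20 → 23 → 24 → 25; steps 3, 4, 5, 7, 8, 9, 10, 11, 12).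

**Step 8 (key step).** What is most likely to go wrong is a sluggish first ring opening: the alkoxy group stabilises 14 as a vinylogous ester, and at the temperature then needed the siloxyalkyne may decompose, or the vinylketene may be captured by the phenol already formed. The fallback gives up the ring construction and makes the aryl ether classically. Geranyl bromide 1 is used to C-alkylate commercial phloroglucinol (K2CO3, acetone) to 2-geranylphloroglucinol F1. The keto ester 9 is reduced with RuCl[(R,R)-TsDPEN](p-cymene) to methyl (R)-3-[3,4-bis(methoxymethoxy)phenyl]-3-hydroxypropanoate F2. A Mitsunobu reaction (PPh3, diisopropyl azodicarboxylate, PhMe, 0 °C) at the unhindered hydroxyl para to the side chain would give, with inversion, methyl (S)-3-[3,4-bis(methoxymethoxy)phenyl]-3-(4-geranyl-3,5-dihydroxyphenoxy)propanoate F3. Saponification gives (S)-3-[3,4-bis(methoxymethoxy)phenyl]-3-(4-geranyl-3,5-dihydroxyphenoxy)propanoic acid F4, and ring closure as in step 10 returns to the route at 24. This path has its own weaknesses: competition between the three phenols, and partial loss of configuration at the electron-rich benzylic carbon.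

**Step 7.** The exchange may be too slow with a weak acid, and a stronger one would bring ionisation of the benzylic C–O bond (racemisation, elimination to the cinnamate) and acetal cleavage. The fallback replaces acid catalysis by addition–elimination on a vinylogous acid chloride. Hydrolysis of 13 (dilute aqueous HCl) gives cyclobutane-1,3-dione F5. Oxalyl chloride with catalytic DMF (CH2Cl2, 0 °C) converts its enol into 3-chlorocyclobut-2-en-1-one F6, as larger cyclic 1,3-diones give 3-chloroenones. F6 is used in solution and treated at −20 °C with 10 and 2,6-lutidine, which returns to the route at 14 with the benzylic bond untouched and no acid or alkoxide present.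

**Step 2.** The amide base may isomerise the skipped enyne to an allene or a conjugated enyne, or oxygen transfer to the acetylide may be incomplete. The fallback reaches the ynolate without an acetylide. Carbonylation of 1 (CO, MeOH, Pd(OAc)2, PPh3, i-Pr2NEt) gives methyl (E)-4,8-dimethylnona-3,7-dienoate F7. A Kowalski homologation (LiCHBr2 from CH2Br2 and lithium 2,2,6,6-tetramethylpiperidide at −78 °C, then LiN(SiMe3)2 and n-BuLi) converts the ester into the ynolate 5, and silylation as in step 2 returns to the route at 6. Its own risk is enolisation of the β,γ-unsaturated ester.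

**Step 10.** The trifluoroacetic acid that is released may cleave acetals, protonate the alkenes next to the phenol or ionise the benzylic ether, and intermolecular acylation may compete. The fallback closes ring C with a carbanion instead of an acylium ion, starting from the ester 19. Silylation (i-Pr3SiOTf, 2,6-lutidine) gives methyl (S)-3-[3,4-bis(methoxymethoxy)phenyl]-3-[4-geranyl-3,5-bis(triisopropylsilyloxy)phenoxy]propanoate F8, whose ring A is symmetric. Iodination with N-iodosuccinimide (MeCN, 0 °C) can therefore give only one monoiodide, methyl (S)-3-[3,4-bis(methoxymethoxy)phenyl]-3-[4-geranyl-2-iodo-3,5-bis(triisopropylsilyloxy)phenoxy]propanoate F9. Iodine–magnesium exchange (i-PrMgCl·LiCl, THF, −40 → 0 °C) and Parham-type attack of the aryl Grignard reagent on the ester would give (S)-6-geranyl-3',4'-bis(methoxymethoxy)-5,7-bis(triisopropylsilyloxy)flavanone F10. Buffered fluoride as in step 11 removes both silyl groups and returns to the route at 24.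

## Further compounds

F1 | step 8 | 2-geranylphloroglucinol | CC(C)=CCC/C(C)=C/Cc1c(O)cc(O)cc1O
F2 | step 8 | methyl (R)-3-[3,4-bis(methoxymethoxy)phenyl]-3-hydroxypropanoate | COC(=O)C[C@H](c1ccc(OCOC)c(OCOC)c1)O
F3 | step 8 | methyl (S)-3-[3,4-bis(methoxymethoxy)phenyl]-3-(4-geranyl-3,5-dihydroxyphenoxy)propanoate | CC(C)=CCC/C(C)=C/Cc1c(O)cc(O[C@@H](CC(=O)OC)c2ccc(OCOC)c(OCOC)c2)cc1O
F4 | step 8 | (S)-3-[3,4-bis(methoxymethoxy)phenyl]-3-(4-geranyl-3,5-dihydroxyphenoxy)propanoic acid | CC(C)=CCC/C(C)=C/Cc1c(O)cc(O[C@@H](CC(=O)O)c2ccc(OCOC)c(OCOC)c2)cc1O
F5 | step 7 | cyclobutane-1,3-dione | O=C1CC(=O)C1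
F6 | step 7 | 3-chlorocyclobut-2-en-1-one | O=C1C=C(Cl)C1
F7 | step 2 | methyl (E)-4,8-dimethylnona-3,7-dienoate | CC(C)=CCC/C(C)=C/CC(=O)OC
F8 | step 10 | methyl (S)-3-[3,4-bis(methoxymethoxy)phenyl]-3-[4-geranyl-3,5-bis(triisopropylsilyloxy)phenoxy]propanoate | CC(C)=CCC/C(C)=C/Cc1c(O[Si](C(C)C)(C(C)C)C(C)C)cc(O[C@@H](CC(=O)OC)c2ccc(OCOC)c(OCOC)c2)cc1O[Si](C(C)C)(C(C)C)C(C)C
F9 | step 10 | methyl (S)-3-[3,4-bis(methoxymethoxy)phenyl]-3-[4-geranyl-2-iodo-3,5-bis(triisopropylsilyloxy)phenoxy]propanoate | CC(C)=CCC/C(C)=C/Cc1c(O[Si](C(C)C)(C(C)C)C(C)C)cc(O[C@@H](CC(=O)OC)c2ccc(OCOC)c(OCOC)c2)c(I)c1O[Si](C(C)C)(C(C)C)C(C)C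
F10 | step 10 | (S)-6-geranyl-3',4'-bis(methoxymethoxy)-5,7-bis(triisopropylsilyloxy)flavanone | CC(C)=CCC/C(C)=C/Cc1c(O[Si](C(C)C)(C(C)C)C(C)C)cc2c(c1O[Si](C(C)C)(C(C)C)C(C)C)C(=O)C[C@@H](c1ccc(OCOC)c(OCOC)c1)O2
A1 | alternative 1 | 2-diazo-1-[2-{[3,4-bis(tert-butyldimethylsilyloxy)phenyl]methoxy}-4,6-bis(tert-butyldimethylsilyloxy)-5-geranylphenyl]ethan-1-one | CC(C)=CCC/C(C)=C/Cc1c(O[Si](C)(C)C(C)(C)C)cc(OCc2ccc(O[Si](C)(C)C(C)(C)C)c(O[Si](C)(C)C(C)(C)C)c2)c(C(=O)C=[N+]=[N-])c1O[Si](C)(C)C(C)(C)C
A2 | alternative 1 | (S)-5,7,3',4'-tetra-O-tert-butyldimethylsilyl nymphaeol A | CC(C)=CCC/C(C)=C/Cc1c(O[Si](C)(C)C(C)(C)C)cc2c(c1O[Si](C)(C)C(C)(C)C)C(=O)C[C@@H](c1ccc(O[Si](C)(C)C(C)(C)C)c(O[Si](C)(C)C(C)(C)C)c1)O2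
A3 | alternative 2 | 3-geranyl-6-hydroxy-2,4-bis(methoxymethoxy)benzaldehyde | CC(C)=CCC/C(C)=C/Cc1c(OCOC)cc(O)c(C=O)c1OCOC
A4 | alternative 2 | 3,4-bis(methoxymethoxy)styrene | C=Cc1ccc(OCOC)c(OCOC)c1
A5 | alternative 2 | (2S,4S)-6-geranyl-4-methoxy-5,7,3',4'-tetrakis(methoxymethoxy)flavan (2,4-cis) | CC(C)=CCC/C(C)=C/Cc1c(OCOC)cc2c(c1OCOC)[C@@H](OC)C[C@@H](c1ccc(OCOC)c(OCOC)c1)O2
A6 | alternative 3 | methyl 4-{(2S)-2-[3,4-bis(methoxymethoxy)phenyl]-4-oxo-3,4-dihydro-2H-pyran-6-yl}-2-geranyl-3-oxobutanoate | CC(C)=CCC/C(C)=C/CC(C(=O)OC)C(=O)CC1=CC(=O)C[C@@H](c2ccc(OCOC)c(OCOC)c2)O1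
A7 | alternative 3 | (S)-3',4'-di-O-methoxymethyl nymphaeol A (identical with 24) | CC(C)=CCC/C(C)=C/Cc1c(O)cc2c(c1O)C(=O)C[C@@H](c1ccc(OCOC)c(OCOC)c1)O2
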